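**Retrosynthetic overview**

1. The ring (C1 carbonyl, C2 allyl-bearing, C3, C4 quaternary methoxy carbon, C5 methoxy enol-ether carbon, C6) is the C5 methyl enol ether of a 4,4-disubstituted cyclohex-4-ene-1,3-dione. C5–OMe is therefore methanol added to an ynone, and C2=C3 is an aldol condensation of the ketone α-CH2 with a quaternary aldehyde. The only ring is closed last, from the acyclic keto ynal 18.
2. 18 comes from alkynol 15 and pent-4-enal (acetylide addition, then oxidation of both alcohols).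
3. 15 comes from thioester 8 by Fukuyama arylation at C7, ionic deoxygenation, ester reduction and desilylation.
4. The C4/C8 diad comes from an anti-selective, Sn(OTf)2/pybox-catalysed Mukaiyama aldol of the thiopropionate silyl ketene acetal 5 with the alkynyl keto ester 3, followed by O-methylation.

Key step: step 11

Assumption: the Sn(OTf)2/Ph-pybox catalyst is taken to be face-selective on the alkynyl keto ester, as it is on pyruvate esters; whichever ligand antipode delivers (2R,3R)-7 is the one to use. The S-ethyl thioester replaces the S-tert-butyl one because it couples more readily in step 5.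

**Step 1**
Reactants: 1 bis(trimethylsilyl)acetylene; 2 methyl chlorooxoacetate
Product: 3 methyl 2-oxo-4-(trimethylsilyl)but-3-ynoate
Conditions: AlCl3, CH2Cl2, 0 °C
Reagents that add atoms: none
Why: Friedel–Crafts-type ipso-acylation of an alkynylsilane, in which the acylium ion attacks the silicon-bearing carbon, Me3SiCl is lost, and the electron-poor ynone resists a second acylation.

**Step 2**
Reactants: 4 S-ethyl propanethioate
Product: 5 (Z)-1-(ethylsulfanyl)-1-(trimethylsilyloxy)prop-1-ene (methyl cis to SEt)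
Conditions: LiN(iPr)2, THF, −78 °C; Me3SiCl
Reagents that add atoms: chlorotrimethylsilane, C[Si](C)(C)Cl
Why: Kinetic enolisation of the thioester and O-silylation (silyl ketene acetal formation); in THF without a polar additive the enolate has methyl trans to OLi, which should give the (Z) isomer.

**Step 3**
Reactants: 3 methyl 2-oxo-4-(trimethylsilyl)but-3-ynoate; 5 (Z)-1-(ethylsulfanyl)-1-(trimethylsilyloxy)prop-1-ene
Product: 7 methyl (2R,3R)-4-(ethylsulfanyl)-2-hydroxy-3-methyl-4-oxo-2-[(trimethylsilyl)ethynyl]butanoate, via aldol silyl ether 6 (not isolated)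
Conditions: Sn(OTf)2 (10 mol %), Ph-pybox (11 mol %, antipode giving (2R,3R)-7), CH2Cl2, −78 °C; then 1 M HCl, THF
Reagents that add atoms: none
Why: Catalytic enantioselective Mukaiyama aldol addition to an α-keto ester chelated to the chiral divalent tin Lewis acid, where the ligand shields one ketone face (setting C4) and the open transition state of this catalyst family gives the anti OH/CH3 relationship (setting C8), while the silyl cap on the alkyne blocks conjugate addition.

**Step 4**
Reactants: 7 methyl (2R,3R)-4-(ethylsulfanyl)-2-hydroxy-3-methyl-4-oxo-2-[(trimethylsilyl)ethynyl]butanoate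
Product: 8 methyl (2R,3R)-4-(ethylsulfanyl)-2-methoxy-3-methyl-4-oxo-2-[(trimethylsilyl)ethynyl]butanoate
Conditions: MeOTf, 2,6-di-tert-butyl-4-methylpyridine, CH2Cl2, rt to 40 °C
Reagents that add atoms: methyl trifluoromethanesulfonate, COS(=O)(=O)C(F)(F)F
Why: O-alkylation with a hard methylating agent and a hindered pyridine base; no metal alkoxide is formed, so the β-hydroxy thioester should not undergo retro-aldol cleavage, and no stereocentre is touched.

**Step 5**
Reactants: 8 methyl (2R,3R)-4-(ethylsulfanyl)-2-methoxy-3-methyl-4-oxo-2-[(trimethylsilyl)ethynyl]butanoate; 9 4-bromo-1,2-dimethoxybenzene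
Product: 12 methyl (2R,3R)-4-(3,4-dimethoxyphenyl)-2-methoxy-3-methyl-4-oxo-2-[(trimethylsilyl)ethynyl]butanoate, via arylmagnesium bromide 10 (not isolated), via arylzinc chloride 11 (not isolated)
Conditions: 9, Mg, THF; ZnCl2, 0 °C; then 8, PdCl2(PPh3)2 (5 mol %), THF–toluene, rt; 1 M HCl work-up
Reagents that add atoms: none
Why: Fukuyama cross-coupling, in which zerovalent palladium inserts into the C(O)–S bond, the arylzinc transfers the aryl group and reductive elimination gives the ketone; the mild arylzinc should leave the ester, the silyl alkyne and the C8–H untouched.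

**Step 6**
Reactants: 12 methyl (2R,3R)-4-(3,4-dimethoxyphenyl)-2-methoxy-3-methyl-4-oxo-2-[(trimethylsilyl)ethynyl]butanoate
Product: 13 methyl (2R,3S)-4-(3,4-dimethoxyphenyl)-2-methoxy-3-methyl-2-[(trimethylsilyl)ethynyl]butanoate
Conditions: Et3SiH (4 equiv), CF3CO2H, CH2Cl2, 0 °C to rt
Reagents that add atoms: none
Why: Ionic hydrogenation, where the protonated electron-rich aryl ketone takes hydride from the silane, the benzylic alcohol ionises to the 3,4-dimethoxybenzyl cation and a second hydride gives the methylene, as is routine for 4-aryl-4-oxobutanoates; the descriptor at C8 changes only through priorities.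

**Step 7**
Reactants: 13 methyl (2R,3S)-4-(3,4-dimethoxyphenyl)-2-methoxy-3-methyl-2-[(trimethylsilyl)ethynyl]butanoate
Product: 14 (2R,3S)-4-(3,4-dimethoxyphenyl)-2-methoxy-3-methyl-2-[(trimethylsilyl)ethynyl]butan-1-ol
Conditions: LiBH4, THF, 0 °C to rt
Reagents that add atoms: none
Why: Hydride reduction of the α-alkoxy ester to the primary alcohol; LiBH4 should not touch the silyl alkyne or the aryl ethers.

**Step 8**
Reactants: 14 (2R,3S)-4-(3,4-dimethoxyphenyl)-2-methoxy-3-methyl-2-[(trimethylsilyl)ethynyl]butan-1-ol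
Product: 15 (2R,3S)-4-(3,4-dimethoxyphenyl)-2-ethynyl-2-methoxy-3-methylbutan-1-ol
Conditions: K2CO3, MeOH, rt
Reagents that add atoms: none
Why: Base-catalysed methanolysis of the alkynyl C–Si bond (protodesilylation).

**Step 9**
Reactants: 15 (2R,3S)-4-(3,4-dimethoxyphenyl)-2-ethynyl-2-methoxy-3-methylbutan-1-ol; 16 pent-4-enal
Product: 17 (2R)-2-[(2S)-1-(3,4-dimethoxyphenyl)propan-2-yl]-2-methoxynon-8-en-3-yne-1,5-diol (both C5 epimers)
Conditions: nBuLi (2.1 equiv), THF, −78 °C; then 16, −78 to 0 °C; H2O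
Reagents that add atoms: none
Why: Acetylide addition to an aldehyde by the lithium alkoxide–acetylide dianion, which reacts through carbon; the new carbinol centre is uncontrolled and is erased by the next oxidation.

**Step 10**
Reactants: 17 (2R)-2-[(2S)-1-(3,4-dimethoxyphenyl)propan-2-yl]-2-methoxynon-8-en-3-yne-1,5-diol
Product: 18 (2R)-2-[(2S)-1-(3,4-dimethoxyphenyl)propan-2-yl]-2-methoxy-5-oxonon-8-en-3-ynal
Conditions: Dess–Martin periodinane (3 equiv), NaHCO3, CH2Cl2, 0 °C to rt; used at once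
Reagents that add atoms: none
Why: Dess–Martin oxidation of the primary and the propargylic secondary alcohol in one operation; the aldehyde has no α-hydrogen, so C4 cannot epimerise, and the buffer protects the ynone.

**Step 11**
Reactants: 18 (2R)-2-[(2S)-1-(3,4-dimethoxyphenyl)propan-2-yl]-2-methoxy-5-oxonon-8-en-3-ynal
Product: 21 (4S)-4-[(2S)-1-(3,4-dimethoxyphenyl)propan-2-yl]-4,5-dimethoxy-2-(prop-2-en-1-yl)cyclohexa-2,5-dien-1-one, via β-methoxy enone 19 (not isolated), via aldol 20 (not isolated)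
Conditions: PMe3 (20 mol %), MeOH, 0 °C to rt; then K2CO3 (0.5 equiv), 0 °C to rt
Reagents that add atoms: methanol, CO
Why: PMe3 adds to C5 of the ynone, methanol protonates the allenolate and the methoxide so released adds to the β-phosphonium enone and expels the phosphine (phosphine-catalysed oxa-Michael addition of an alcohol to an ynone), forming the C5–O bond at the only electrophilic alkyne carbon; C4 has no hydrogen, so the zwitterion cannot divert into ynone-to-dienone isomerisation. Once carbonate is present, the E and Z enol ethers 19 should interconvert by reversible methoxide addition–elimination, and only the isomer with C4 cis to the C1 carbonyl can close. The base enolises C1 toward C2, its only sp3 α-position, and the enolate attacks the non-enolisable, α-alkoxy-activated aldehyde C3 in a 6-(enolendo)-exo-trig aldol addition (intramolecular aldol condensation of a keto aldehyde), closing the six-membered ring; E1cB loss of water from 20 then gives the cross-conjugated dienone irreversibly and pulls the equilibria forward. No stereocentre is formed: C4 is quaternary and C8 is not acidic, so both pass through unchanged, and the C2/C3 centres of 20 vanish on dehydration. The step needs the oxa-Michael addition to be complete before any alkoxide is present, because retro-Claisen loss of the formyl group from the ynone would expel a stabilised allenolate; running the neutral phosphine stage first secures this, and the enol ether sits at C5 by construction, so no diketone O-methylation regiochemistry arises.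

**Compound list**

1 | bis(trimethylsilyl)acetylene | C[Si](C)(C)C#C[Si](C)(C)C | starting material
2 | methyl chlorooxoacetate | COC(=O)C(=O)Cl | starting material
3 | methyl 2-oxo-4-(trimethylsilyl)but-3-ynoate | COC(=O)C(=O)C#C[Si](C)(C)C | intermediate
4 | S-ethyl propanethioate | CCC(=O)SCC | starting material
5 | (Z)-1-(ethylsulfanyl)-1-(trimethylsilyloxy)prop-1-ene | C/C=C(\SCC)O[Si](C)(C)C | intermediate
6 | methyl (2R,3R)-4-(ethylsulfanyl)-3-methyl-4-oxo-2-(trimethylsilyloxy)-2-[(trimethylsilyl)ethynyl]butanoate | COC(=O)[C@@](O[Si](C)(C)C)([C@@H](C)C(=O)SCC)C#C[Si](C)(C)C | intermediate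
7 | methyl (2R,3R)-4-(ethylsulfanyl)-2-hydroxy-3-methyl-4-oxo-2-[(trimethylsilyl)ethynyl]butanoate | COC(=O)[C@@](O)([C@@H](C)C(=O)SCC)C#C[Si](C)(C)C | intermediate
8 | methyl (2R,3R)-4-(ethylsulfanyl)-2-methoxy-3-methyl-4-oxo-2-[(trimethylsilyl)ethynyl]butanoate | COC(=O)[C@@](OC)([C@@H](C)C(=O)SCC)C#C[Si](C)(C)C | intermediate
9 | 4-bromo-1,2-dimethoxybenzene | COc1ccc(Br)cc1OC | starting material
10 | (3,4-dimethoxyphenyl)magnesium bromide | COc1ccc([Mg]Br)cc1OC | intermediate
11 | (3,4-dimethoxyphenyl)zinc chloride | COc1ccc([Zn]Cl)cc1OC | intermediate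
12 | methyl (2R,3R)-4-(3,4-dimethoxyphenyl)-2-methoxy-3-methyl-4-oxo-2-[(trimethylsilyl)ethynyl]butanoate | COC(=O)[C@@](OC)([C@@H](C)C(=O)c1ccc(OC)c(OC)c1)C#C[Si](C)(C)C | intermediate
13 | methyl (2R,3S)-4-(3,4-dimethoxyphenyl)-2-methoxy-3-methyl-2-[(trimethylsilyl)ethynyl]butanoate | COC(=O)[C@@](OC)([C@@H](C)Cc1ccc(OC)c(OC)c1)C#C[Si](C)(C)C | intermediate
14 | (2R,3S)-4-(3,4-dimethoxyphenyl)-2-methoxy-3-methyl-2-[(trimethylsilyl)ethynyl]butan-1-ol | OC[C@@](OC)([C@@H](C)Cc1ccc(OC)c(OC)c1)C#C[Si](C)(C)C | intermediate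
15 | (2R,3S)-4-(3,4-dimethoxyphenyl)-2-ethynyl-2-methoxy-3-methylbutan-1-ol | OC[C@@](OC)([C@@H](C)Cc1ccc(OC)c(OC)c1)C#C | intermediate
16 | pent-4-enal | C=CCCC=O | starting material
17 | (2R)-2-[(2S)-1-(3,4-dimethoxyphenyl)propan-2-yl]-2-methoxynon-8-en-3-yne-1,5-diol (C5 epimers) | OC[C@@](OC)([C@@H](C)Cc1ccc(OC)c(OC)c1)C#CC(O)CCC=C | intermediate
18 | (2R)-2-[(2S)-1-(3,4-dimethoxyphenyl)propan-2-yl]-2-methoxy-5-oxonon-8-en-3-ynal | O=C[C@@](OC)([C@@H](C)Cc1ccc(OC)c(OC)c1)C#CC(=O)CCC=C | intermediate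
19 | (2R)-2-[(2S)-1-(3,4-dimethoxyphenyl)propan-2-yl]-2,3-dimethoxy-5-oxonona-3,8-dienal (E/Z mixture expected; the cyclising 3E isomer is drawn) | O=C[C@@](OC)([C@@H](C)Cc1ccc(OC)c(OC)c1)/C(OC)=C\C(=O)CCC=C | intermediate
20 | (4S)-4-[(2S)-1-(3,4-dimethoxyphenyl)propan-2-yl]-5-hydroxy-3,4-dimethoxy-6-(prop-2-en-1-yl)cyclohex-2-en-1-one (C5/C6 isomers) | C=CCC1C(O)[C@@](OC)([C@@H](C)Cc2ccc(OC)c(OC)c2)C(OC)=CC1=O | intermediate
21 | (4S)-4-[(2S)-1-(3,4-dimethoxyphenyl)propan-2-yl]-4,5-dimethoxy-2-(prop-2-en-1-yl)cyclohexa-2,5-dien-1-one | C=CCC1=C[C@@](OC)([C@@H](C)Cc2ccc(OC)c(OC)c2)C(OC)=CC1=O | target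

**Step count**

Total steps: 11. Longest linear sequence: 10 steps (steps 1, 3–11 from compound 1 or 2).

**Steps most likely to fail**

Step 11. The formyl group may be lost by retro-Claisen fragmentation of its hemiacetal alkoxide, or the sequence may stall at the enol ether geometry that cannot cyclise or at the aldol stage. The fallback sets out from 18 and returns at 21, closing the ring stepwise under Lewis-acid conditions. From 18 only the phosphine-catalysed methanol addition is run and 19 is isolated. Me3SiOTf/Et3N (CH2Cl2, −78 °C) converts it into the silyl dienol ether (2R)-2-[(2S)-1-(3,4-dimethoxyphenyl)propan-2-yl]-2,3-dimethoxy-5-(trimethylsilyloxy)nona-3,5,8-trienal F1. BF3·OEt2 at −78 °C then effects an intramolecular Mukaiyama aldol addition; the Lewis acid should also let the push–pull double bond rotate into the cyclisable geometry, and 20 is isolated. MsCl/Et3N gives the mesylate of 20, (4S)-4-[(2S)-1-(3,4-dimethoxyphenyl)propan-2-yl]-3,4-dimethoxy-5-(methylsulfonyloxy)-6-(prop-2-en-1-yl)cyclohex-2-en-1-one F2, and DBU eliminates it to 21.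

Step 3. The slim alkynyl group may not let the tin catalyst distinguish the ketone faces or hold the anti topology, so diastereo- or enantioselectivity could erode. The fallback sets out from 3 and 5 and returns at 15. It uses the better-documented syn-selective copper catalyst and then exchanges the roles of the ester and the alkyne at C4, which corrects the relative configuration.
- Cu(OTf)2/(R,R)-tBu-box (10 mol %, CH2Cl2, −78 °C; ligand antipode chosen by analogy with pyruvate) should give the silyl ether methyl (2S,3R)-4-(ethylsulfanyl)-3-methyl-4-oxo-2-(trimethylsilyloxy)-2-[(trimethylsilyl)ethynyl]butanoate F3, and 1 M HCl then the syn adduct methyl (2S,3R)-4-(ethylsulfanyl)-2-hydroxy-3-methyl-4-oxo-2-[(trimethylsilyl)ethynyl]butanoate F4.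
- The conditions of steps 4–6 carry F4 to the methyl ether methyl (2S,3R)-4-(ethylsulfanyl)-2-methoxy-3-methyl-4-oxo-2-[(trimethylsilyl)ethynyl]butanoate F5, the aryl ketone methyl (2S,3R)-4-(3,4-dimethoxyphenyl)-2-methoxy-3-methyl-4-oxo-2-[(trimethylsilyl)ethynyl]butanoate F6 and the ester methyl (2S,3S)-4-(3,4-dimethoxyphenyl)-2-methoxy-3-methyl-2-[(trimethylsilyl)ethynyl]butanoate F7.
- K2CO3/MeOH gives the terminal alkyne methyl (2S,3S)-4-(3,4-dimethoxyphenyl)-2-ethynyl-2-methoxy-3-methylbutanoate F8, and H2 over Pd/CaCO3 poisoned with Pb(OAc)2 and quinoline gives the vinyl ester methyl (2R,3S)-4-(3,4-dimethoxyphenyl)-2-ethenyl-2-methoxy-3-methylbutanoate F9.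
- iBu2AlH at −78 °C gives the aldehyde (2R,3S)-4-(3,4-dimethoxyphenyl)-2-ethenyl-2-methoxy-3-methylbutanal F10, and dimethyl (1-diazo-2-oxopropyl)phosphonate/K2CO3/MeOH gives the enyne 4-[(2S,3R)-3-ethenyl-3-methoxy-2-methylpent-4-yn-1-yl]-1,2-dimethoxybenzene F11.
- OsO4 (cat.)/NaIO4/2,6-lutidine cleaves the vinyl group to the ynal (2R,3S)-4-(3,4-dimethoxyphenyl)-2-ethynyl-2-methoxy-3-methylbutanal F12, and NaBH4 reduces it to 15.

Step 4. Alkylation of the hindered, electron-poor tertiary alcohol may be slow enough that S-alkylation of the thioester or decomposition competes. The fallback sets out from 7 and returns at 13, methylating only after the β-carbonyl has gone, when a simple Williamson reaction is safe. Fukuyama coupling of 7 with 11 (as in step 5) gives the hydroxy ketone methyl (2R,3R)-4-(3,4-dimethoxyphenyl)-2-hydroxy-3-methyl-4-oxo-2-[(trimethylsilyl)ethynyl]butanoate F13. Et3SiH/CF3CO2H gives methyl (2R,3S)-4-(3,4-dimethoxyphenyl)-2-hydroxy-3-methyl-2-[(trimethylsilyl)ethynyl]butanoate F14, and NaH/MeI in THF at 0 °C gives 13.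

**Further compounds**

F1 | step 11 | (2R)-2-[(2S)-1-(3,4-dimethoxyphenyl)propan-2-yl]-2,3-dimethoxy-5-(trimethylsilyloxy)nona-3,5,8-trienal | O=C[C@@](OC)([C@@H](C)Cc1ccc(OC)c(OC)c1)C(OC)=CC(O[Si](C)(C)C)=CCC=C
F2 | step 11 | (4S)-4-[(2S)-1-(3,4-dimethoxyphenyl)propan-2-yl]-3,4-dimethoxy-5-(methylsulfonyloxy)-6-(prop-2-en-1-yl)cyclohex-2-en-1-one | C=CCC1C(OS(C)(=O)=O)[C@@](OC)([C@@H](C)Cc2ccc(OC)c(OC)c2)C(OC)=CC1=O
F3 | step 3 | methyl (2S,3R)-4-(ethylsulfanyl)-3-methyl-4-oxo-2-(trimethylsilyloxy)-2-[(trimethylsilyl)ethynyl]butanoate | COC(=O)[C@](O[Si](C)(C)C)([C@@H](C)C(=O)SCC)C#C[Si](C)(C)C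
F4 | step 3 | methyl (2S,3R)-4-(ethylsulfanyl)-2-hydroxy-3-methyl-4-oxo-2-[(trimethylsilyl)ethynyl]butanoate | COC(=O)[C@](O)([C@@H](C)C(=O)SCC)C#C[Si](C)(C)C
F5 | step 3 | methyl (2S,3R)-4-(ethylsulfanyl)-2-methoxy-3-methyl-4-oxo-2-[(trimethylsilyl)ethynyl]butanoate | COC(=O)[C@](OC)([C@@H](C)C(=O)SCC)C#C[Si](C)(C)C
F6 | step 3 | methyl (2S,3R)-4-(3,4-dimethoxyphenyl)-2-methoxy-3-methyl-4-oxo-2-[(trimethylsilyl)ethynyl]butanoate | COC(=O)[C@](OC)([C@@H](C)C(=O)c1ccc(OC)c(OC)c1)C#C[Si](C)(C)C
F7 | step 3 | methyl (2S,3S)-4-(3,4-dimethoxyphenyl)-2-methoxy-3-methyl-2-[(trimethylsilyl)ethynyl]butanoate | COC(=O)[C@](OC)([C@@H](C)Cc1ccc(OC)c(OC)c1)C#C[Si](C)(C)C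
F8 | step 3 | methyl (2S,3S)-4-(3,4-dimethoxyphenyl)-2-ethynyl-2-methoxy-3-methylbutanoate | COC(=O)[C@](OC)([C@@H](C)Cc1ccc(OC)c(OC)c1)C#C
F9 | step 3 | methyl (2R,3S)-4-(3,4-dimethoxyphenyl)-2-ethenyl-2-methoxy-3-methylbutanoate | COC(=O)[C@](OC)([C@@H](C)Cc1ccc(OC)c(OC)c1)C=C
F10 | step 3 | (2R,3S)-4-(3,4-dimethoxyphenyl)-2-ethenyl-2-methoxy-3-methylbutanal | O=C[C@](OC)([C@@H](C)Cc1ccc(OC)c(OC)c1)C=C
F11 | step 3 | 4-[(2S,3R)-3-ethenyl-3-methoxy-2-methylpent-4-yn-1-yl]-1,2-dimethoxybenzene | C#C[C@](OC)([C@@H](C)Cc1ccc(OC)c(OC)c1)C=C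
F12 | step 3 | (2R,3S)-4-(3,4-dimethoxyphenyl)-2-ethynyl-2-methoxy-3-methylbutanal | O=C[C@@](OC)([C@@H](C)Cc1ccc(OC)c(OC)c1)C#C
F13 | step 4 | methyl (2R,3R)-4-(3,4-dimethoxyphenyl)-2-hydroxy-3-methyl-4-oxo-2-[(trimethylsilyl)ethynyl]butanoate | COC(=O)[C@@](O)([C@@H](C)C(=O)c1ccc(OC)c(OC)c1)C#C[Si](C)(C)C
F14 | step 4 | methyl (2R,3S)-4-(3,4-dimethoxyphenyl)-2-hydroxy-3-methyl-2-[(trimethylsilyl)ethynyl]butanoate | COC(=O)[C@@](O)([C@@H](C)Cc1ccc(OC)c(OC)c1)C#C[Si](C)(C)C
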